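The runs are simulated with made-up constants; the scatter is artificial.

Target in the asked flasks is reckoned here from one temperature coefficient, which joins the zeta run's rise of target to the alpha run's fall of substrate, both scaled to the same catalyst charge.

| setting | zeta | alpha | Wednesday's | Sunday's | Thursday's | Monday's |
|---|---|---|---|---|---|---|
| substrate | 2 M | 2 M | 2.0 M | 2.0 M | 2.0 M | 2.0 M |
| coupling partner | 2.6 M | 2.6 M | 2.60 M | 2.60 M | 2.60 M | 2.60 M |
| free catalyst | 110 mM | 240 mM | 160 mM | 160 mM | 160 mM | 160 mM |
| temperature | −45 °C | −10 °C | 20 °C | −35 °C | −40 °C | −20 °C |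
| remark | run made earlier | run made earlier |  |  |  |  |
| time |  |  | 3.0 h | 3.0 h | 3.0 h | 3.0 h |

zeta run (percent of the substrate charged)

| time / h | target / % | substrate / % |
|---|---|---|
| 1.33 | 0 | 99.6 |
| 3.00 | 0.1 | 97.9 |
| 5.00 | 0.9 | 97.0 |
| 6.00 | 1.2 | 95.8 |
| 8.00 | 2.3 | 95.4 |
| 10.0 | 3.2 | 93.7 |

alpha run (percent of the substrate charged)

| time / min | target / % | substrate / % |
|---|---|---|
| 15.0 | 8.4 | 88.8 |
| 30.0 | 17.2 | 78.1 |
| 50.0 | 28.9 | 67.5 |
| 60.0 | 33.6 | 64.3 |
| 80.0 | 42.0 | 54.8 |
| 90.0 | 45.3 | 50.5 |
| 120 | 54.6 | 41.0 |

(standard deviation of a reading: 0.5 percentage points)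

- the numbers in the tables scatter by 0.5 percentage points (one standard deviation)
- steps that have been proposed: substrate + free catalyst -> catalyst intermediate A; coupling partner + catalyst intermediate A <-> catalyst intermediate B; catalyst intermediate B -> released group + catalyst intermediate C; catalyst intermediate C -> free catalyst + target; catalyst intermediate A -> spent catalyst

- ranking by amount of target, in percent of the substrate charged, from high to low, at 3.0 h (Wednesday's / Sunday's / Thursday's / Monday's)
- the amount of target, in percent of the substrate charged of the flask you put first, at 3.0 h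
- the amount of target, in percent of the substrate charged of the flask you put last, at 3.0 h

1. Define k as the pseudo-first-order constant of target formation, taken proportional to catalyst and scaled to the catalyst charge of the asked flasks. The zeta run, after its lag, gains 0.00460 h⁻¹ of the charge, so k = 0.00701 h⁻¹ at its temperature.

2. The alpha run's substrate decay stands in for target formation and gives k = 0.294 h⁻¹.

3. The two values, one from a target rate and one from a substrate rate, give the temperature coefficient E/R = 6410 K, the slope of ln k against 1/T.

4. Monday's then has k = 0.112 h⁻¹, so 28.6% target at the asked time.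

5. Thursday's has k = 0.0128 h⁻¹, and k·t gives 3.84%.

6. That last link is weak, since the zeta line meets zero target at a lag θ = 3.04 h. Shortened by the same coefficient, θ is 1.67 h for Thursday's, and k(t − θ) gives 1.71%.

7. Sunday's has k = 0.0228 h⁻¹, and Wednesday's has k = 3.56 h⁻¹. The reckoned order follows k, which is larger for Wednesday's than for Monday's, for Monday's than for Sunday's, and for Sunday's than for Thursday's. Wednesday's reckons to >99.9%, an extrapolation to a temperature above the alpha run's.

The forecast gives Wednesday's > Monday's > Sunday's > Thursday's, with 88% and 1.2%, its top lower than this reckoning through “catalyst death per turnover”.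

The flasks give Monday's > Wednesday's > Sunday's > Thursday's: 29.4%, 22.1%, 5.29% and 2.07%.

    substrate + free catalyst → catalyst intermediate A (k = 0.0180 M⁻¹ min⁻¹, Ea = 48.0 kJ mol⁻¹)
    coupling partner + catalyst intermediate A ⇌ catalyst intermediate B (K = 0.470 M⁻¹, k = 0.110 M⁻¹ min⁻¹, Ea = 40.0 kJ mol⁻¹, ΔH = −37.0 kJ mol⁻¹)
    catalyst intermediate B → released group + catalyst intermediate C (k = 3.30 min⁻¹, Ea = 70.0 kJ mol⁻¹)
    catalyst intermediate C → free catalyst + target (k = 0.150 min⁻¹, Ea = 73.0 kJ mol⁻¹)
    catalyst intermediate A → spent catalyst (k = 0.00430 min⁻¹, Ea = 86.0 kJ mol⁻¹)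
    (constants at −20 °C)

Thursday's stands at 2.07% against the reckoned 1.71%. Carried by E/R = 6410 K, Wednesday's k gives that flask's own 22.1% in 0.0702 h, far shorter than the asked time, and Wednesday's flask shows 22.1% target with spent catalyst >99.9% at 1.50 h, then 22.1% target at 30.0 h. Monday's has spent catalyst 6.96% at 3.00 h.

Thursday's left until 8.0 h: the same E/R gives k(t − θ) = 8.10%. The flask gives 8.40%.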